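Retrosynthetic cuts: the fourteen O–benzyl bonds; C2–C1′ of the middle unit (anomeric acetate + aryl–boron donor); O1–C2 and C3–C4 of middle ring C (o-quinone methide + enamine of benzyloxyacetaldehyde); middle C4–lower C8 (salicylaldehyde + 8-lithiated catechin ether); the formyl carbon–C4a bond; upper C4–middle C8 (epicatechin C4 cation + cyclohexane-1,3-dione, whose ring becomes middle ring A).
Enabling feature: middle C4 is a diarylmethine on C4a, next to the O1-bearing C8a, so O1–C8a–C4a–C4 is the heterodiene of an o-quinone methide and ring C lacks only C2 and C3.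
Forward order: upper unit + dione, aromatisation to middle ring A, ortho-formylation, addition of the lower unit (benzhydrol), amine-catalysed annulation of middle ring C, attachment of ring B at C2, global hydrogenolysis.
Stereochemistry: upper and lower C2/C3 come from (−)-epicatechin and (+)-catechin; upper C4 from anti attack on the C4 cation (step 4); middle C3/C4 from the (S)-prolinol silyl ether catalyst and anti approach to the E-methide (step 12); middle C2 from axial attack on the ring C oxocarbenium ion (step 15).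

Key step: step 12

Assumption and notation: the carbinol carbon made in step 11 and the anomeric carbon of the lactol and its acetate are carried as epimer mixtures, since both become trigonal before they are fixed; "penta-O-benzyl" means the 3,5,7,3′,4′-pentabenzyl ether, "4β-yl" means attachment through C4 trans to the 3-benzyloxy group; 3,4-bis(benzyloxy)phenylboronic acid is taken as purchasable. The free arene 1,2-bis(benzyloxy)benzene is not used as the ring B donor because it is far less nucleophilic than the benzylated ring A carbons already present; an ipso-transferring boron donor is used instead.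

Step 1
Reactants: 1 (−)-epicatechin
Product: 2 5,7,3′,4′-tetra-O-benzylepicatechin
Conditions: BnBr (4.4 equiv), K2CO3, DMF, 0 °C → rt
Reagents that add atoms: benzyl bromide, BrCc1ccccc1
Why: Williamson etherification under carbonate conditions should alkylate only the four phenols and leave the much less acidic secondary 3-OH and both stereocentres untouched.

Step 2
Reactants: 2 5,7,3′,4′-tetra-O-benzylepicatechin
Product: 3 5,7,3′,4′-tetra-O-benzyl-4β-(2-ethoxyethoxy)epicatechin
Conditions: DDQ, 2-ethoxyethanol, CH2Cl2, rt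
Reagents that add atoms: 2-ethoxyethanol, OCCOCC
Why: DDQ benzylic oxidation, in which hydride abstraction from C4 is assisted by the 5,7-dialkoxy ring A, should give a cation that the alcohol captures anti to the C2 aryl and C3 hydroxyl groups (4β, 3,4-trans), installing a leaving group whose configuration has no later consequence.

Step 3
Reactants: 3 5,7,3′,4′-tetra-O-benzyl-4β-(2-ethoxyethoxy)epicatechin
Product: 4 3,5,7,3′,4′-penta-O-benzyl-4β-(2-ethoxyethoxy)epicatechin
Conditions: NaH, BnBr, n-Bu4NI (cat.), DMF, 0 °C → rt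
Reagents that add atoms: benzyl bromide, BrCc1ccccc1
Why: Williamson etherification of the secondary alkoxide, to which the C4 ether is inert, with no free phenol left that could open ring C under base.

Step 4
Reactants: 4 3,5,7,3′,4′-penta-O-benzyl-4β-(2-ethoxyethoxy)epicatechin + 5 cyclohexane-1,3-dione
Product: 6 2-(penta-O-benzylepicatechin-4β-yl)cyclohexane-1,3-dione (enol form)
Conditions: 5 (5 equiv), Me3SiOSO2CF3 (0.2 equiv), CH2Cl2, −40 → 0 °C
Reagents that add atoms: none
Why: Acid-catalysed SN1 alkylation of a 1,3-dicarbonyl compound, in which ionisation of the C4 ether gives the benzylic cation and the enol carbon C2 of the dione attacks anti to the cis-disposed C2 aryl and C3 benzyloxy groups (new C4–C bond β, 3,4-trans), any O-alkylated enol ether re-ionising and funnelling to the C-alkylated product.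

Step 5
Reactants: 6 2-(penta-O-benzylepicatechin-4β-yl)cyclohexane-1,3-dione
Product: 7 3-(benzyloxy)-2-(penta-O-benzylepicatechin-4β-yl)cyclohex-2-en-1-one
Conditions: BnBr, Cs2CO3, DMF, rt
Reagents that add atoms: benzyl bromide, BrCc1ccccc1
Why: O-alkylation of the vinylogous acid (Williamson type), in which the bulky C2 substituent should block C-benzylation and the symmetry of the dione allows only one enol ether.

Step 6
Reactants: 7 3-(benzyloxy)-2-(penta-O-benzylepicatechin-4β-yl)cyclohex-2-en-1-one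
Product: 9 3-(benzyloxy)-2-(penta-O-benzylepicatechin-4β-yl)phenol, via α′-phenylselenide 8 (not isolated)
Conditions: LiN(iPr)2, THF, −78 °C; PhSeCl, −78 °C; then 30% H2O2, pyridine, CH2Cl2, 0 °C → rt
Reagents that add atoms: none
Why: Kinetic α′-deprotonation of the vinylogous ester and selenenylation at C6, followed by oxidation and selenoxide syn-elimination, should give a cross-conjugated dienone that tautomerises to the phenol, so that the former enol ether oxygen ends as the only protected resorcinol oxygen.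

Step 7
Reactants: 9 3-(benzyloxy)-2-(penta-O-benzylepicatechin-4β-yl)phenol
Product: 10 4-(benzyloxy)-2-hydroxy-3-(penta-O-benzylepicatechin-4β-yl)benzaldehyde
Conditions: MgCl2, Et3N, (CH2O)n, MeCN, reflux; then 1 M HCl
Reagents that add atoms: paraformaldehyde (formaldehyde), C=O
Why: Casnati–Skattebøl ortho-formylation, in which the magnesium phenoxide delivers formaldehyde through a six-membered chelate to the only free ortho position and a second formaldehyde oxidises the benzylic alkoxide to the aldehyde, the para position staying untouched.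

Step 8
Reactants: 11 (+)-catechin
Product: 12 5,7,3′,4′-tetra-O-benzylcatechin
Conditions: BnBr (4.4 equiv), K2CO3, DMF, 0 °C → rt
Reagents that add atoms: benzyl bromide, BrCc1ccccc1
Why: Williamson etherification of the four phenols as in step 1, leaving the 3-OH free and the 2,3-trans stereocentres untouched.

Step 9
Reactants: 12 5,7,3′,4′-tetra-O-benzylcatechin
Product: 13 8-bromo-5,7,3′,4′-tetra-O-benzylcatechin
Conditions: N-bromosuccinimide (1.0 equiv), CH2Cl2, −78 → 0 °C
Reagents that add atoms: N-bromosuccinimide, O=C1CCC(=O)N1Br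
Why: Electrophilic aromatic bromination of the electron-rich ring A, which in 5,7-dialkoxyflavan-3-ols should occur at C8 in preference to C6 and so marks the future linkage carbon.

Step 10
Reactants: 13 8-bromo-5,7,3′,4′-tetra-O-benzylcatechin
Product: 14 8-bromo-3,5,7,3′,4′-penta-O-benzylcatechin
Conditions: NaH, BnBr, n-Bu4NI (cat.), DMF, 0 °C → rt
Reagents that add atoms: benzyl bromide, BrCc1ccccc1
Why: Williamson etherification of the secondary alkoxide, with no free phenol present so that base-induced C2 epimerisation is not expected.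

Step 11
Reactants: 14 8-bromo-3,5,7,3′,4′-penta-O-benzylcatechin + 10 4-(benzyloxy)-2-hydroxy-3-(penta-O-benzylepicatechin-4β-yl)benzaldehyde
Product: 17 [4-(benzyloxy)-2-hydroxy-3-(penta-O-benzylepicatechin-4β-yl)phenyl](penta-O-benzylcatechin-8-yl)methanol (carbinol epimers), via aryllithium 15 (not isolated), via sodium phenoxide 16 (not isolated)
Conditions: 14, n-BuLi, THF, −78 °C; separately 10, NaH, THF, 0 °C; phenoxide solution added to the aryllithium, −78 → −30 °C; then H2O; chromatography on Et3N-deactivated silica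
Reagents that add atoms: none
Why: Bromine–lithium exchange followed by 1,2-addition of the aryllithium to the aldehyde, whose acidic phenol is masked beforehand as the sodium phenoxide, should form the diaryl carbinol regiospecifically at catechin C8, and the new carbinol centre need not be controlled because it becomes trigonal in step 12.

Step 12
Reactants: 17 [4-(benzyloxy)-2-hydroxy-3-(penta-O-benzylepicatechin-4β-yl)phenyl](penta-O-benzylcatechin-8-yl)methanol + 18 benzyloxyacetaldehyde
Product: 22 (3R,4R)-3,7-bis(benzyloxy)-4-(penta-O-benzylcatechin-8-yl)-8-(penta-O-benzylepicatechin-4β-yl)chroman-2-ol (3,4-trans; anomer mixture), via enamine 19 (not isolated), via o-quinone methide 20 (not isolated), via aminal 21 (not isolated)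
Conditions: 18 (3 equiv), (S)-2-[diphenyl(trimethylsilyloxy)methyl]pyrrolidine (20 mol%), PhCO2H (20 mol%), CHCl3, 0 °C → rt
Reagents that add atoms: none
Why: Benzoic acid should ionise the doubly activated benzhydrol 17 to E-o-quinone methide 20 while aldehyde 18 condenses with the amine to E-enamine 19; the enamine α-carbon adds to the methide carbon (C3–C4 bond), the freed phenoxide closes on the iminium carbon (O1–C2 bond) to aminal 21, and water released in the flask hydrolyses 21 to lactol 22 and returns the amine. The closest known reaction type is the secondary-amine-catalysed Michael addition/hemiacetalisation (formal [4+2]) of aldehydes with o-quinone methides generated in situ from o-hydroxybenzhydrols, which gives trans-3,4-disubstituted chroman-2-ols. Ring C closes stepwise, the second bond by 6-exo-trig attack of the C8a oxygen on the iminium carbon. C3 is set by the catalyst, whose diphenyl(silyloxy)methyl group shields one face of the s-trans E-enamine so that the (S)-amine should deliver the 3R configuration, and C4 by an anti (open) approach of the enamine to the E-methide that places the catechin-8-yl group trans to the 3-benzyloxy group (4R), which is also the more stable arrangement; C2 stays a mixture. The step needs regioselectivity, secured because the only free oxygen ortho to the methide is the one on C8a, and chemoselectivity for the enamine over the electron-rich ring A carbons, secured by the far higher nucleophilicity of the enamine and the excess of 18.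

Step 13
Reactants: 22 (3R,4R)-3,7-bis(benzyloxy)-4-(penta-O-benzylcatechin-8-yl)-8-(penta-O-benzylepicatechin-4β-yl)chroman-2-ol
Product: 23 (3R,4R)-3,7-bis(benzyloxy)-4-(penta-O-benzylcatechin-8-yl)-8-(penta-O-benzylepicatechin-4β-yl)chroman-2-yl acetate (anomer mixture)
Conditions: Ac2O, pyridine, 4-(dimethylamino)pyridine (cat.), CH2Cl2, 0 °C → rt
Reagents that add atoms: acetic anhydride, CC(=O)OC(C)=O
Why: Base-mediated O-acylation of the lactol hydroxyl, the only free OH in the molecule, should give an ionisable anomeric acetate without exposing the acid-labile diarylmethine centres to acid.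

Step 14
Reactants: 24 3,4-bis(benzyloxy)phenylboronic acid
Product: 25 potassium [3,4-bis(benzyloxy)phenyl]trifluoroborate
Conditions: KHF2 (3 equiv), MeOH/H2O, rt
Reagents that add atoms: potassium hydrogen difluoride KHF2, [K+].[F-].F
Why: Fluoride exchange at boron is the standard conversion of a boronic acid into its bench-stable trifluoroborate salt.

Step 15
Reactants: 23 (3R,4R)-3,7-bis(benzyloxy)-4-(penta-O-benzylcatechin-8-yl)-8-(penta-O-benzylepicatechin-4β-yl)chroman-2-yl acetate + 25 potassium [3,4-bis(benzyloxy)phenyl]trifluoroborate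
Product: 27 tetradeca-O-benzyl epicatechin-(4β→8)-epifisetinidol-(4β→8)-catechin, via aryldifluoroborane 26 (not isolated)
Conditions: 25 (4 equiv), BF3·OEt2 (4 equiv), CH2Cl2, 0 °C, 15 min; then 23, −40 → 0 °C; aq. NaHCO3
Reagents that add atoms: none
Why: Lewis acid-promoted substitution of an anomeric acetate by an organotrifluoroborate, in which aryldifluoroborane 26 should ionise the acetate to the chroman-2-yl oxocarbenium ion and transfer its aryl group from boron (ipso) within the ion pair faster than the benzylated ring A carbons can compete, while axial attack on the half-chair that holds the 3-benzyloxy and 4-aryl groups pseudoequatorial, anti to the C4 aryl group, should place the new aryl group cis to O3 and trans to the C4 aryl (2R), in line with the 1,2-cis preference of six-membered oxocarbenium ions bearing an adjacent alkoxy group.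

Step 16
Reactants: 27 tetradeca-O-benzyl epicatechin-(4β→8)-epifisetinidol-(4β→8)-catechin
Product: 28 epicatechin-(4β→8)-epifisetinidol-(4β→8)-catechin (CNP0270097.1)
Conditions: H2 (1 atm), Pd(OH)2 on carbon, THF/MeOH/H2O, rt
Reagents that add atoms: none
Why: Catalytic hydrogenolysis of the fourteen benzyl ethers should release all phenols and the three secondary alcohols without touching the C4–C8 bonds or the pyran C–O bonds, and no stereocentre is affected.

Compound list
1 | (−)-epicatechin, (2R,3R)-flavan-3,5,7,3′,4′-pentol | Oc1cc(O)c2c(c1)O[C@H](c1ccc(O)c(O)c1)[C@H](O)C2 | starting material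
2 | 5,7,3′,4′-tetra-O-benzylepicatechin (3-OH free) | c9ccccc9COc1cc(OCc9ccccc9)c2c(c1)O[C@H](c3ccc(OCc9ccccc9)c(OCc9ccccc9)c3)[C@H](O)C2 | intermediate
3 | 5,7,3′,4′-tetra-O-benzyl-4β-(2-ethoxyethoxy)epicatechin (2,3-cis, 3,4-trans) | c9ccccc9COc1cc(OCc9ccccc9)c2c(c1)O[C@H](c3ccc(OCc9ccccc9)c(OCc9ccccc9)c3)[C@H](O)[C@H]2OCCOCC | intermediate
4 | 3,5,7,3′,4′-penta-O-benzyl-4β-(2-ethoxyethoxy)epicatechin | c9ccccc9COc1cc(OCc9ccccc9)c2c(c1)O[C@H](c3ccc(OCc9ccccc9)c(OCc9ccccc9)c3)[C@H](OCc9ccccc9)[C@H]2OCCOCC | intermediate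
5 | cyclohexane-1,3-dione | O=C1CCCC(=O)C1 | starting material
6 | 2-(3,5,7,3′,4′-penta-O-benzylepicatechin-4β-yl)cyclohexane-1,3-dione, drawn as its enol | c9ccccc9COc1cc(OCc9ccccc9)c2c(c1)O[C@H](c3ccc(OCc9ccccc9)c(OCc9ccccc9)c3)[C@H](OCc9ccccc9)[C@H]2C4=C(O)CCCC4=O | intermediate
7 | 3-(benzyloxy)-2-(3,5,7,3′,4′-penta-O-benzylepicatechin-4β-yl)cyclohex-2-en-1-one | c9ccccc9COc1cc(OCc9ccccc9)c2c(c1)O[C@H](c3ccc(OCc9ccccc9)c(OCc9ccccc9)c3)[C@H](OCc9ccccc9)[C@H]2C4=C(OCc9ccccc9)CCCC4=O | intermediate
8 | 6-(phenylselanyl) derivative of 7 (C6 epimers; not isolated) | c9ccccc9COc1cc(OCc9ccccc9)c2c(c1)O[C@H](c3ccc(OCc9ccccc9)c(OCc9ccccc9)c3)[C@H](OCc9ccccc9)[C@H]2C4=C(OCc9ccccc9)CCC([Se]c9ccccc9)C4=O | intermediate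
9 | 3-(benzyloxy)-2-(3,5,7,3′,4′-penta-O-benzylepicatechin-4β-yl)phenol | c9ccccc9COc1cc(OCc9ccccc9)c2c(c1)O[C@H](c3ccc(OCc9ccccc9)c(OCc9ccccc9)c3)[C@H](OCc9ccccc9)[C@H]2c4c(OCc9ccccc9)cccc4O | intermediate
10 | 4-(benzyloxy)-2-hydroxy-3-(3,5,7,3′,4′-penta-O-benzylepicatechin-4β-yl)benzaldehyde | c9ccccc9COc1cc(OCc9ccccc9)c2c(c1)O[C@H](c3ccc(OCc9ccccc9)c(OCc9ccccc9)c3)[C@H](OCc9ccccc9)[C@H]2c4c(OCc9ccccc9)ccc(C=O)c4O | intermediate
11 | (+)-catechin, (2R,3S)-flavan-3,5,7,3′,4′-pentol | Oc1cc(O)c2c(c1)O[C@H](c1ccc(O)c(O)c1)[C@@H](O)C2 | starting material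
12 | 5,7,3′,4′-tetra-O-benzylcatechin (3-OH free) | c9ccccc9COc1cc(OCc9ccccc9)c2c(c1)O[C@H](c3ccc(OCc9ccccc9)c(OCc9ccccc9)c3)[C@@H](O)C2 | intermediate
13 | 8-bromo-5,7,3′,4′-tetra-O-benzylcatechin | c9ccccc9COc1cc(OCc9ccccc9)c2c(c1Br)O[C@H](c3ccc(OCc9ccccc9)c(OCc9ccccc9)c3)[C@@H](O)C2 | intermediate
14 | 8-bromo-3,5,7,3′,4′-penta-O-benzylcatechin | c9ccccc9COc1cc(OCc9ccccc9)c2c(c1Br)O[C@H](c3ccc(OCc9ccccc9)c(OCc9ccccc9)c3)[C@@H](OCc9ccccc9)C2 | intermediate
15 | 8-lithio-3,5,7,3′,4′-penta-O-benzylcatechin (not isolated) | [Li]c1c(OCc9ccccc9)cc(OCc9ccccc9)c2c1O[C@H](c3ccc(OCc9ccccc9)c(OCc9ccccc9)c3)[C@@H](OCc9ccccc9)C2 | intermediate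
16 | sodium phenoxide of 10 (not isolated) | [Na+].c9ccccc9COc1cc(OCc9ccccc9)c2c(c1)O[C@H](c3ccc(OCc9ccccc9)c(OCc9ccccc9)c3)[C@H](OCc9ccccc9)[C@H]2c4c(OCc9ccccc9)ccc(C=O)c4[O-] | intermediate
17 | o-hydroxybenzhydrol: [4-(benzyloxy)-2-hydroxy-3-(penta-O-benzylepicatechin-4β-yl)phenyl](penta-O-benzylcatechin-8-yl)methanol, carbinol epimers | c9ccccc9COc1cc(OCc9ccccc9)c2c(c1)O[C@H](c3ccc(OCc9ccccc9)c(OCc9ccccc9)c3)[C@H](OCc9ccccc9)[C@H]2c4c(OCc9ccccc9)ccc(c4O)C(O)c1c(OCc9ccccc9)cc(OCc9ccccc9)c2c1O[C@H](c3ccc(OCc9ccccc9)c(OCc9ccccc9)c3)[C@@H](OCc9ccccc9)C2 | intermediate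
18 | benzyloxyacetaldehyde | O=CCOCc1ccccc1 | starting material
19 | (E)-enamine of 18 and (S)-2-[diphenyl(trimethylsilyloxy)methyl]pyrrolidine (not isolated) | c1ccccc1CO/C=C/N1CCC[C@H]1C(c1ccccc1)(c1ccccc1)O[Si](C)(C)C | intermediate
20 | (E)-o-quinone methide: 3-(benzyloxy)-6-[(penta-O-benzylcatechin-8-yl)methylidene]-2-(penta-O-benzylepicatechin-4β-yl)cyclohexa-2,4-dien-1-one (not isolated) | c9ccccc9COc1cc(OCc9ccccc9)c2c(c1)O[C@H](c3ccc(OCc9ccccc9)c(OCc9ccccc9)c3)[C@H](OCc9ccccc9)[C@H]2C4=C(OCc9ccccc9)C=C/C(=C\c1c(OCc9ccccc9)cc(OCc9ccccc9)c2c1O[C@H](c3ccc(OCc9ccccc9)c(OCc9ccccc9)c3)[C@@H](OCc9ccccc9)C2)C4=O | intermediate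
21 | cyclic N,O-aminal: 22 with the C2 hydroxyl replaced by the catalyst nitrogen (C2 epimers; not isolated) | c9ccccc9COc1cc(OCc9ccccc9)c2c(c1)O[C@H](c3ccc(OCc9ccccc9)c(OCc9ccccc9)c3)[C@H](OCc9ccccc9)[C@H]2c4c(OCc9ccccc9)ccc5c4OC(N6CCC[C@H]6C(c7ccccc7)(c7ccccc7)O[Si](C)(C)C)[C@H](OCc9ccccc9)[C@H]5c1c(OCc9ccccc9)cc(OCc9ccccc9)c2c1O[C@H](c3ccc(OCc9ccccc9)c(OCc9ccccc9)c3)[C@@H](OCc9ccccc9)C2 | intermediate
22 | lactol: (3R,4R)-3,7-bis(benzyloxy)-4-(penta-O-benzylcatechin-8-yl)-8-(penta-O-benzylepicatechin-4β-yl)chroman-2-ol, 3,4-trans, anomer mixture | c9ccccc9COc1cc(OCc9ccccc9)c2c(c1)O[C@H](c3ccc(OCc9ccccc9)c(OCc9ccccc9)c3)[C@H](OCc9ccccc9)[C@H]2c4c(OCc9ccccc9)ccc5c4OC(O)[C@H](OCc9ccccc9)[C@H]5c1c(OCc9ccccc9)cc(OCc9ccccc9)c2c1O[C@H](c3ccc(OCc9ccccc9)c(OCc9ccccc9)c3)[C@@H](OCc9ccccc9)C2 | intermediate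
23 | anomeric acetate of 22 (anomer mixture) | c9ccccc9COc1cc(OCc9ccccc9)c2c(c1)O[C@H](c3ccc(OCc9ccccc9)c(OCc9ccccc9)c3)[C@H](OCc9ccccc9)[C@H]2c4c(OCc9ccccc9)ccc5c4OC(OC(C)=O)[C@H](OCc9ccccc9)[C@H]5c1c(OCc9ccccc9)cc(OCc9ccccc9)c2c1O[C@H](c3ccc(OCc9ccccc9)c(OCc9ccccc9)c3)[C@@H](OCc9ccccc9)C2 | intermediate
24 | 3,4-bis(benzyloxy)phenylboronic acid | OB(O)c1ccc(OCc2ccccc2)c(OCc2ccccc2)c1 | starting material
25 | potassium [3,4-bis(benzyloxy)phenyl]trifluoroborate | [K+].F[B-](F)(F)c1ccc(OCc2ccccc2)c(OCc2ccccc2)c1 | intermediate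
26 | [3,4-bis(benzyloxy)phenyl]difluoroborane (not isolated) | FB(F)c1ccc(OCc2ccccc2)c(OCc2ccccc2)c1 | intermediate
27 | tetradeca-O-benzyl epicatechin-(4β→8)-epifisetinidol-(4β→8)-catechin; middle unit (2R,3R,4R), 2,3-cis, 3,4-trans | c9ccccc9COc1cc(OCc9ccccc9)c2c(c1)O[C@H](c3ccc(OCc9ccccc9)c(OCc9ccccc9)c3)[C@H](OCc9ccccc9)[C@H]2c4c(OCc9ccccc9)ccc5c4O[C@H](c6ccc(OCc9ccccc9)c(OCc9ccccc9)c6)[C@H](OCc9ccccc9)[C@H]5c1c(OCc9ccccc9)cc(OCc9ccccc9)c2c1O[C@H](c3ccc(OCc9ccccc9)c(OCc9ccccc9)c3)[C@@H](OCc9ccccc9)C2 | intermediate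
28 | epicatechin-(4β→8)-epifisetinidol-(4β→8)-catechin (CNP0270097.1) | Oc1cc(O)c2c(c1)O[C@H](c1ccc(O)c(O)c1)[C@H](O)[C@H]2c1c(O)ccc2c1O[C@H](c1ccc(O)c(O)c1)[C@H](O)[C@H]2c1c(O)cc(O)c2c1O[C@H](c1ccc(O)c(O)c1)[C@@H](O)C2 | target

Total step count: 16.
Longest linear sequence: 12 steps (steps 1–7, 11, 12, 13, 15, 16, from (−)-epicatechin).

Steps most likely to fail

Step 12. The enamine may add too slowly to the crowded, strongly stabilised methide carbon, so that the cation is consumed by Friedel–Crafts self-condensation with ring A carbons. It may also react through the Z-enamine or the other methide face, which would erode control at C3 and C4. The fallback sets out from 17 and returns at 22, replacing amine catalysis by a stoichiometric chiral auxiliary. Commercial (S)-4-benzyl-3-(benzyloxyacetyl)oxazolidin-2-one is enolised with TiCl4 and i-Pr2NEt in CH2Cl2 at −78 °C, and 17 is added so that the Lewis acid ionises it. SN1-type alkylation of the chelated Z-enolate on the face away from the auxiliary benzyl group should give the N-acyl oxazolidinone adduct F2 with the same 3R sense. Warming with 4-(dimethylamino)pyridine lets the free phenol displace the auxiliary to give the 3,4-trans chroman-2-one F3. Reduction with i-Bu2AlH in CH2Cl2 at −78 °C then leads to lactol 22.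

Step 15. Aryl transfer from boron may be outrun by capture of the oxocarbenium ion by ring A carbons of a second molecule. BF3 may also heterolyse the acid-labile C4–C8 bonds, or the facial bias at C2 may be insufficient.

Step 11. Proton transfer may quench the hindered 2,6-dialkoxyaryllithium before it adds, or it may fail to add to the deactivated phenoxide aldehyde. The fallback sets out from 9 (with 14 as the source of the partner) and returns at 17, inverting the polarity of the union. Aryllithium 15 is quenched with DMF to give 8-formyl-3,5,7,3′,4′-penta-O-benzylcatechin F1. Phenol 9, taken before formylation and deprotonated with EtMgBr in toluene, then undergoes ortho-specific hydroxyalkylation by F1 through a six-membered magnesium chelate. This forms the C4–C4a bond at the only free ortho position and delivers benzhydrol 17 directly, making step 7 unnecessary.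

Further compounds
F1 | step 11 | 8-formyl-3,5,7,3′,4′-penta-O-benzylcatechin | O=Cc1c(OCc9ccccc9)cc(OCc9ccccc9)c2c1O[C@H](c3ccc(OCc9ccccc9)c(OCc9ccccc9)c3)[C@@H](OCc9ccccc9)C2
F2 | step 12 | (S)-4-benzyl-3-{(2R,3R)-2-(benzyloxy)-3-[4-(benzyloxy)-2-hydroxy-3-(penta-O-benzylepicatechin-4β-yl)phenyl]-3-(penta-O-benzylcatechin-8-yl)propanoyl}oxazolidin-2-one | c9ccccc9COc1cc(OCc9ccccc9)c2c(c1)O[C@H](c3ccc(OCc9ccccc9)c(OCc9ccccc9)c3)[C@H](OCc9ccccc9)[C@H]2c4c(OCc9ccccc9)ccc(c4O)[C@H](c1c(OCc9ccccc9)cc(OCc9ccccc9)c2c1O[C@H](c3ccc(OCc9ccccc9)c(OCc9ccccc9)c3)[C@@H](OCc9ccccc9)C2)[C@@H](OCc9ccccc9)C(=O)N5C(=O)OC[C@@H]5Cc9ccccc9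
F3 | step 12 | (3R,4R)-3,7-bis(benzyloxy)-4-(penta-O-benzylcatechin-8-yl)-8-(penta-O-benzylepicatechin-4β-yl)chroman-2-one | c9ccccc9COc1cc(OCc9ccccc9)c2c(c1)O[C@H](c3ccc(OCc9ccccc9)c(OCc9ccccc9)c3)[C@H](OCc9ccccc9)[C@H]2c4c(OCc9ccccc9)ccc5c4OC(=O)[C@H](OCc9ccccc9)[C@H]5c1c(OCc9ccccc9)cc(OCc9ccccc9)c2c1O[C@H](c3ccc(OCc9ccccc9)c(OCc9ccccc9)c3)[C@@H](OCc9ccccc9)C2
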